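The disconnection is the C2–C1' bond that links the pyranone ring (ring C) to ring B. Because the benzopyranone core carries oxygen on C3, C5, C6, C7 and C8, its single remaining ring hydrogen sits on C2, between O1 and the 3-methoxy group, and is acidic. The key step turns this C–H into a C–Zn bond and couples it under palladium catalysis with an aryl iodide whose iodine marks C1', the one unhindered position of the 3',5'-dioxy-4'-methoxy ring. One operation therefore unites two finished halves without closing a ring. Its precursor is 5,7-bis(benzyloxy)-3,6,8-trimethoxychromone, assembled from a mirror-symmetric pentaoxygenated benzene, methoxyacetyl chloride and a one-carbon amide acetal.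

Key step: step 9

Assumption: 1,3,5-tris(benzyloxy)benzene, 2-methoxyresorcinol and TMPZnCl·LiCl (THF solution) are taken as catalogue items.

Step 1
Reactants: 1 1,3,5-tris(benzyloxy)benzene
Product: 2 1,3,5-tris(benzyloxy)-2,4-dibromobenzene
Conditions: NBS (2.0 equiv), CH2Cl2, 0 °C, dark
Reagents that add atoms: N-bromosuccinimide, O=C1CCC(=O)N1Br
Why: Electrophilic aromatic bromination of a phloroglucinol triether is fast under ionic conditions, and since each bromine lowers the reactivity of the ring a little, two equivalents of NBS at 0 °C should stop at the 2,4-dibromide without touching the benzylic positions.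

Step 2
Reactants: 2 1,3,5-tris(benzyloxy)-2,4-dibromobenzene
Product: 3 1,3,5-tris(benzyloxy)-2,4-dimethoxybenzene
Conditions: NaOMe (8 equiv, 25% in MeOH), CuI (0.3 equiv), DMF, 110 °C, argon
Reagents that add atoms: sodium methoxide, [Na+].[O-]C
Why: Ullmann-type copper-catalysed methoxylation (a monovalent copper methoxide, oxidative addition of the aryl bromide, C–O reductive elimination) is the standard way to convert electron-rich aryl bromides flanked by alkoxy groups into aryl methyl ethers, and benzyl aryl ethers are inert to methoxide.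

Step 3
Reactants: 3 1,3,5-tris(benzyloxy)-2,4-dimethoxybenzene; 4 methoxyacetyl chloride
Product: 5 2-methoxy-1-[2,4,6-tris(benzyloxy)-3,5-dimethoxyphenyl]ethan-1-one
Conditions: SnCl4 (1.2 equiv), CH2Cl2, −40 to 0 °C; aqueous work-up
Reagents that add atoms: none
Why: Friedel–Crafts acylation at the only ring C–H of 3, which is ortho, ortho and para to three alkoxy groups and therefore strongly nucleophilic, so a mild Lewis acid at low temperature should suffice, sparing the benzyl ethers and limiting decarbonylation of the methoxyacetyl cation; any benzyl group lost next to the new ketone only anticipates step 4.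

Step 4
Reactants: 5 2-methoxy-1-[2,4,6-tris(benzyloxy)-3,5-dimethoxyphenyl]ethan-1-one
Product: 6 1-[4,6-bis(benzyloxy)-2-hydroxy-3,5-dimethoxyphenyl]-2-methoxyethan-1-one
Conditions: MgBr2·OEt2 (2 equiv), toluene/Et2O, 60 °C; aqueous work-up
Reagents that add atoms: none
Why: Chelation-controlled ether cleavage in which MgBr2 bridges the ketone oxygen and one ortho benzyloxy oxygen and bromide attacks the benzylic carbon; the magnesium phenoxide chelate then keeps the carbonyl away from the second ortho benzyl ether, the para benzyl ether has no chelate, and the mirror symmetry of 5 makes the two ortho groups equivalent.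

Step 5
Reactants: 6 1-[4,6-bis(benzyloxy)-2-hydroxy-3,5-dimethoxyphenyl]-2-methoxyethan-1-one
Product: 8 5,7-bis(benzyloxy)-3,6,8-trimethoxy-4H-chromen-4-one, via enaminone 7 (not isolated)
Conditions: Me2NCH(OMe)2 (3 equiv), toluene, 100 °C; evaporate; then AcOH, 70 °C
Reagents that add atoms: N,N-dimethylformamide dimethyl acetal, CN(C)C(OC)OC
Why: Condensation of the activated α-methylene with the amide acetal gives the enaminone (its double-bond geometry is of no consequence), and acid then promotes 6-endo-trig conjugate addition of the phenol to the aminomethylene carbon with loss of dimethylamine, the usual enaminone route to chromones, which here inserts C2 between O1 and C3.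

Step 6
Reactants: 9 2-methoxyresorcinol (2-methoxybenzene-1,3-diol)
Product: 10 2-methoxy-1,3-bis(methoxymethoxy)benzene
Conditions: MOMCl (2.6 equiv), i-Pr2NEt (3 equiv), CH2Cl2, 0 °C to rt
Reagents that add atoms: chloromethyl methyl ether, COCCl
Why: Base-mediated O-alkylation of both phenols (Williamson-type acetal formation); MOM is chosen because it offers no aromatic C–H to the later borylation and withstands amide bases, organozinc reagents and palladium.

Step 7
Reactants: 10 2-methoxy-1,3-bis(methoxymethoxy)benzene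
Product: 11 2-[4-methoxy-3,5-bis(methoxymethoxy)phenyl]-4,4,5,5-tetramethyl-1,3,2-dioxaborolane
Conditions: [Ir(OMe)(cod)]2 (1.5 mol %), 4,4'-di-tert-butyl-2,2'-bipyridine (3 mol %), B2pin2 (1.0 equiv), THF, 80 °C
Reagents that add atoms: bis(pinacolato)diboron, CC1(C)OB(OC1(C)C)B1OC(C)(C)C(C)(C)O1
Why: Iridium-catalysed aromatic C–H borylation is governed by sterics, and in this 1,2,3-trisubstituted benzene C5 is the only C–H without an ortho substituent, so boron should enter para to the methoxy group.

Step 8
Reactants: 11 2-[4-methoxy-3,5-bis(methoxymethoxy)phenyl]-4,4,5,5-tetramethyl-1,3,2-dioxaborolane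
Product: 12 5-iodo-2-methoxy-1,3-bis(methoxymethoxy)benzene
Conditions: CuI (10 mol %), 1,10-phenanthroline (20 mol %), KI (1.5 equiv), MeOH/H2O, air, 80 °C
Reagents that add atoms: potassium iodide, [K+].[I-]
Why: Copper-mediated aerobic ipso-iododeboronation (boron-to-copper transmetalation, oxidation to trivalent copper, C–I reductive elimination) replaces boron at the same carbon under neutral conditions that the MOM acetals tolerate.

Step 9
Reactants: 8 5,7-bis(benzyloxy)-3,6,8-trimethoxy-4H-chromen-4-one; 12 5-iodo-2-methoxy-1,3-bis(methoxymethoxy)benzene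
Product: 14 5,7-bis(benzyloxy)-3,6,8,4'-tetramethoxy-3',5'-bis(methoxymethoxy)flavone, via chromon-2-ylzinc chloride 13 (not isolated)
Conditions: TMPZnCl·LiCl (1.3 equiv), THF, −30 to 25 °C; then 12 (1.2 equiv), Pd(dba)2 (3 mol %), P(2-furyl)3 (6 mol %), THF, 50 °C
Reagents that add atoms: TMPZnCl·LiCl, CC1(C)CCCC(C)(C)N1[Zn]Cl.[Li+].[Cl-] (supplies the ZnCl of intermediate 13 only; none of its atoms remain in 14)
Why: The hindered zinc amide, guided by the C4 carbonyl and the 3-methoxy oxygen, removes the proton at C2 of ring C to give a covalent carbon–zinc species that, unlike a 2-lithiochromone, should not open the pyranone ring; zerovalent palladium then inserts into the C–I bond of 12, zinc-to-palladium transmetalation follows and reductive elimination forms the C2–C1' bond. The closest known reaction type is the C2 zincation of chromones with TMP-zinc bases followed by Negishi cross-coupling with aryl halides to give flavones. No ring is closed and no stereocentre is created. Site selectivity on the chromone is secured by the substitution pattern, because C3, C5, C6, C7 and C8 all bear oxygen and C2–H, next to O1, is the only ring C–H and the most acidic one. On ring B the coupling site is fixed by the iodine at C1', which has no ortho substituent, so oxidative addition and reductive elimination are unhindered. Benzyl, MOM and methyl ethers and the ketone should tolerate the mild, non-nucleophilic zinc base.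

Step 10
Reactants: 14 5,7-bis(benzyloxy)-3,6,8,4'-tetramethoxy-3',5'-bis(methoxymethoxy)flavone
Product: 16 5,7,3',5'-tetrahydroxy-3,6,8,4'-tetramethoxyflavone, via debenzylated bis-MOM flavone 15 (not isolated)
Conditions: H2 (1 atm), 10% Pd/C, THF/MeOH, rt; filter through Celite; then conc. HCl (cat.), MeOH, 45 °C
Reagents that add atoms: none
Why: Hydrogenolysis over palladium cleaves only the two benzylic C–O bonds (the tetrasubstituted, conjugated C2=C3 bond of a flavone is not reduced at 1 atm), and acid-catalysed acetal exchange with methanol then frees the two ring B phenols without affecting the four methyl ethers.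

Compound list
1 | 1,3,5-tris(benzyloxy)benzene | c1ccc(COc2cc(OCc3ccccc3)cc(OCc3ccccc3)c2)cc1 | starting material
2 | 1,3,5-tris(benzyloxy)-2,4-dibromobenzene | Brc1c(OCc2ccccc2)cc(OCc2ccccc2)c(Br)c1OCc1ccccc1 | intermediate
3 | 1,3,5-tris(benzyloxy)-2,4-dimethoxybenzene | COc1c(OCc2ccccc2)cc(OCc2ccccc2)c(OC)c1OCc1ccccc1 | intermediate
4 | methoxyacetyl chloride | COCC(=O)Cl | starting material
5 | 2-methoxy-1-[2,4,6-tris(benzyloxy)-3,5-dimethoxyphenyl]ethan-1-one | COCC(=O)c1c(OCc2ccccc2)c(OC)c(OCc2ccccc2)c(OC)c1OCc1ccccc1 | intermediate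
6 | 1-[4,6-bis(benzyloxy)-2-hydroxy-3,5-dimethoxyphenyl]-2-methoxyethan-1-one | COCC(=O)c1c(O)c(OC)c(OCc2ccccc2)c(OC)c1OCc1ccccc1 | intermediate
7 | (Z)-1-[4,6-bis(benzyloxy)-2-hydroxy-3,5-dimethoxyphenyl]-3-(dimethylamino)-2-methoxyprop-2-en-1-one (amino group trans to the carbonyl) | CN(C)/C=C(\OC)C(=O)c1c(O)c(OC)c(OCc2ccccc2)c(OC)c1OCc1ccccc1 | intermediate
8 | 5,7-bis(benzyloxy)-3,6,8-trimethoxy-4H-chromen-4-one | COc1coc2c(OC)c(OCc3ccccc3)c(OC)c(OCc3ccccc3)c2c1=O | intermediate
9 | 2-methoxyresorcinol (2-methoxybenzene-1,3-diol) | COc1c(O)cccc1O | starting material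
10 | 2-methoxy-1,3-bis(methoxymethoxy)benzene | COCOc1cccc(OCOC)c1OC | intermediate
11 | 2-[4-methoxy-3,5-bis(methoxymethoxy)phenyl]-4,4,5,5-tetramethyl-1,3,2-dioxaborolane | COCOc1cc(B2OC(C)(C)C(C)(C)O2)cc(OCOC)c1OC | intermediate
12 | 5-iodo-2-methoxy-1,3-bis(methoxymethoxy)benzene | COCOc1cc(I)cc(OCOC)c1OC | intermediate
13 | [5,7-bis(benzyloxy)-3,6,8-trimethoxy-4-oxo-4H-chromen-2-yl]zinc chloride (LiCl complex) | COc1c([Zn]Cl)oc2c(OC)c(OCc3ccccc3)c(OC)c(OCc3ccccc3)c2c1=O | intermediate
14 | 5,7-bis(benzyloxy)-3,6,8,4'-tetramethoxy-3',5'-bis(methoxymethoxy)flavone | COCOc1cc(-c2oc3c(OC)c(OCc4ccccc4)c(OC)c(OCc4ccccc4)c3c(=O)c2OC)cc(OCOC)c1OC | intermediate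
15 | 5,7-dihydroxy-3,6,8,4'-tetramethoxy-3',5'-bis(methoxymethoxy)flavone | COCOc1cc(-c2oc3c(OC)c(O)c(OC)c(O)c3c(=O)c2OC)cc(OCOC)c1OC | intermediate
16 | 5,7,3',5'-tetrahydroxy-3,6,8,4'-tetramethoxyflavone | COc1c(O)cc(-c2oc3c(OC)c(O)c(OC)c(O)c3c(=O)c2OC)cc1O | target

Total step count: 10 steps.
Longest linear sequence: 7 steps (steps 1, 2, 3, 4, 5, 9 and 10); steps 6 to 8 form the three-step ring B branch.

Steps most likely to fail

Step 2. Reductive loss of bromine (hydrodebromination) may outrun C–O bond formation at the two doubly flanked positions, so that one or both carbons end up unsubstituted. The fallback sets out from 2 and replaces copper catalysis by an organolithium oxidation sequence, one bromine at a time. Bromine–lithium exchange (n-BuLi, 1.05 equiv, THF, −78 °C, faster than benzylic deprotonation) should give [2,4,6-tris(benzyloxy)-3-bromophenyl]lithium F1. Trapping with B(OMe)3 would give dimethyl [2,4,6-tris(benzyloxy)-3-bromophenyl]boronate F2, and oxidation of the crude boronate with H2O2/NaOH would give 2,4,6-tris(benzyloxy)-3-bromophenol F3. O-Methylation (MeI, K2CO3, acetone) would give 1,3,5-tris(benzyloxy)-2-bromo-4-methoxybenzene F4. The same three operations repeated on F4 would pass through [2,4,6-tris(benzyloxy)-3-methoxyphenyl]lithium F5, dimethyl [2,4,6-tris(benzyloxy)-3-methoxyphenyl]boronate F6 and 2,4,6-tris(benzyloxy)-3-methoxyphenol F7, whose methylation comes back to the route at 3.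

Step 3. The Lewis acid may strip or shift benzyl groups before acylation, and the acyl cation may lose carbon monoxide to a methoxymethyl cation that alkylates the ring. The fallback sets out from 3 and makes the aryl–carbonyl bond with a nucleophilic arene instead. Bromination of the last ring C–H (NBS, CH2Cl2, 0 °C) should give 1,3,5-tris(benzyloxy)-2-bromo-4,6-dimethoxybenzene F8. Bromine–lithium exchange (n-BuLi, THF, −78 °C) would give [2,4,6-tris(benzyloxy)-3,5-dimethoxyphenyl]lithium F9. Acylation of F9 with commercial N,2-dimethoxy-N-methylacetamide (the Weinreb amide of methoxyacetic acid) and NH4Cl work-up would come back to the route at 5, with all three benzyl ethers intact.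

Step 9. Deprotonation at C2 may be incomplete, the metalated pyranone may open, or the zinc species may be protonated before it transmetalates. The fallback sets out from 6 and 12 and builds ring C around the C2–C1' bond by a Baker–Venkataraman sequence, with no chromone metalation. Iodine–magnesium exchange on 12 (i-PrMgCl·LiCl, THF, 0 °C) should give [4-methoxy-3,5-bis(methoxymethoxy)phenyl]magnesium chloride F10, and carboxylation with CO2 would give 4-methoxy-3,5-bis(methoxymethoxy)benzoic acid F11. Esterification of the phenol of 6 with F11 (EDC·HCl, DMAP, CH2Cl2) would give 3,5-bis(benzyloxy)-2,4-dimethoxy-6-(2-methoxyacetyl)phenyl 4-methoxy-3,5-bis(methoxymethoxy)benzoate F12. Enolate acyl transfer (LiN(SiMe3)2, THF, −78 to 0 °C) would give 1-[4,6-bis(benzyloxy)-2-hydroxy-3,5-dimethoxyphenyl]-2-methoxy-3-[4-methoxy-3,5-bis(methoxymethoxy)phenyl]propane-1,3-dione F13 (racemic at C2, largely enolised). Cyclodehydration in HCl/MeOH at 60 °C, which also removes the MOM groups, would give 5,7-bis(benzyloxy)-3',5'-dihydroxy-3,6,8,4'-tetramethoxyflavone F14. Hydrogenolysis of F14 (H2, Pd/C, THF/MeOH) comes back to the route at 16.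

Further compounds
F1 | step 2 | [2,4,6-tris(benzyloxy)-3-bromophenyl]lithium | [Li]c1c(OCc2ccccc2)cc(OCc2ccccc2)c(Br)c1OCc1ccccc1
F2 | step 2 | dimethyl [2,4,6-tris(benzyloxy)-3-bromophenyl]boronate | COB(OC)c1c(OCc2ccccc2)cc(OCc2ccccc2)c(Br)c1OCc1ccccc1
F3 | step 2 | 2,4,6-tris(benzyloxy)-3-bromophenol | Oc1c(OCc2ccccc2)cc(OCc2ccccc2)c(Br)c1OCc1ccccc1
F4 | step 2 | 1,3,5-tris(benzyloxy)-2-bromo-4-methoxybenzene | COc1c(OCc2ccccc2)cc(OCc2ccccc2)c(Br)c1OCc1ccccc1
F5 | step 2 | [2,4,6-tris(benzyloxy)-3-methoxyphenyl]lithium | [Li]c1c(OCc2ccccc2)cc(OCc2ccccc2)c(OC)c1OCc1ccccc1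
F6 | step 2 | dimethyl [2,4,6-tris(benzyloxy)-3-methoxyphenyl]boronate | COB(OC)c1c(OCc2ccccc2)cc(OCc2ccccc2)c(OC)c1OCc1ccccc1
F7 | step 2 | 2,4,6-tris(benzyloxy)-3-methoxyphenol | COc1c(OCc2ccccc2)cc(OCc2ccccc2)c(O)c1OCc1ccccc1
F8 | step 3 | 1,3,5-tris(benzyloxy)-2-bromo-4,6-dimethoxybenzene | COc1c(OCc2ccccc2)c(Br)c(OCc2ccccc2)c(OC)c1OCc1ccccc1
F9 | step 3 | [2,4,6-tris(benzyloxy)-3,5-dimethoxyphenyl]lithium | COc1c(OCc2ccccc2)c([Li])c(OCc2ccccc2)c(OC)c1OCc1ccccc1
F10 | step 9 | [4-methoxy-3,5-bis(methoxymethoxy)phenyl]magnesium chloride | COCOc1cc([Mg]Cl)cc(OCOC)c1OC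
F11 | step 9 | 4-methoxy-3,5-bis(methoxymethoxy)benzoic acid | COCOc1cc(C(=O)O)cc(OCOC)c1OC
F12 | step 9 | 3,5-bis(benzyloxy)-2,4-dimethoxy-6-(2-methoxyacetyl)phenyl 4-methoxy-3,5-bis(methoxymethoxy)benzoate | COCC(=O)c1c(OC(=O)c2cc(OCOC)c(OC)c(OCOC)c2)c(OC)c(OCc2ccccc2)c(OC)c1OCc1ccccc1
F13 | step 9 | 1-[4,6-bis(benzyloxy)-2-hydroxy-3,5-dimethoxyphenyl]-2-methoxy-3-[4-methoxy-3,5-bis(methoxymethoxy)phenyl]propane-1,3-dione (racemic) | COCOc1cc(C(=O)C(OC)C(=O)c2c(O)c(OC)c(OCc3ccccc3)c(OC)c2OCc2ccccc2)cc(OCOC)c1OC
F14 | step 9 | 5,7-bis(benzyloxy)-3',5'-dihydroxy-3,6,8,4'-tetramethoxyflavone | COc1c(O)cc(-c2oc3c(OC)c(OCc4ccccc4)c(OC)c(OCc4ccccc4)c3c(=O)c2OC)cc1O
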